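**Plan**

- Cuts, in retrosynthetic order: the four O–benzyl bonds; O1–C2 and C4–C4a/C4–C3 of the acacetin half (o-iodophenol + CO + 4-ethynylanisole); the C8a–O bond, traced back to a formyl group; O1–C2 and C3–C4 of the apigenin half (diketone from a benzoate and a protected phloroacetophenone); and ring B of the apigenin half.
- Enabling feature: ring B of the apigenin half is a 1,4-phenylene with the ether oxygen on C4' and C2 on C1'. C1', C2', C3', C6' map onto C5, C4, C3, C6 of methyl coumalate; C4' and C5' are the two carbons of an ynol ether that already carries the crowded C6–O bond of ring A of the acacetin half.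
- Forward order: protected gallaldehyde → aryl ynol ether → ring B by cycloaddition and CO2 loss → ring C of the apigenin half (Claisen condensation, cyclodehydration) → formyl to phenol → iodide → ring C of the acacetin half by carbonylative annulation → debenzylation.
- Stereochemistry: the target has no stereocentre. The E geometry of the dichlorovinyl ether and the racemic bridgeheads of the bicyclic lactone are transient and are erased.

Key step: step 6

Remark: the terminal ynol ether 9 is assumed to survive a cold, base-washed work-up long enough to be taken straight into step 6 as a solution.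

**Step 1**
Reactants: 1 3,4,5-trihydroxybenzaldehyde
Product: 2 3,4,5-tris(benzyloxy)benzaldehyde
Conditions: BnBr (3.6 equiv), K2CO3, DMF, 60 °C, N2
Reagents that add atoms: benzyl bromide, BrCc1ccccc1
Why: Williamson etherification of all three phenols under carbonate base should go to completion, the aldehyde being inert and the inert atmosphere protecting the pyrogallol from oxidation.

**Step 2**
Reactants: 2 3,4,5-tris(benzyloxy)benzaldehyde
Product: 3 3,5-bis(benzyloxy)-4-hydroxybenzaldehyde
Conditions: MgBr2·OEt2 (1.5 equiv), PhMe–Et2O, reflux; dilute HCl work-up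
Reagents that add atoms: none
Why: Chelation-assisted Lewis acid ether cleavage should remove only the central benzyl group, whose twisted oxygen is the most basic and whose phenoxide is para to the formyl group, the selectivity known for turning 3,4,5-trialkoxybenzaldehydes into their 4-phenols.

**Step 3**
Reactants: 3 3,5-bis(benzyloxy)-4-hydroxybenzaldehyde
Product: 4 2-[3,5-bis(benzyloxy)-4-hydroxyphenyl]-1,3-dioxolane
Conditions: HOCH2CH2OH, PPTS (cat.), PhMe, reflux, Dean–Stark; Et3N quench
Reagents that add atoms: ethylene glycol, OCCO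
Why: Acid-catalysed acetalisation with azeotropic removal of water should mask the aldehyde against n-BuLi in step 5, the free phenol being tolerated as in acetals of other 4-hydroxybenzaldehydes.

**Step 4**
Reactants: 4 2-[3,5-bis(benzyloxy)-4-hydroxyphenyl]-1,3-dioxolane; 5 trichloroethylene
Product: 6 2-[3,5-bis(benzyloxy)-4-{[(E)-1,2-dichloroethenyl]oxy}phenyl]-1,3-dioxolane
Conditions: 5 (1.5 equiv), K2CO3, DMF, 70 °C
Reagents that add atoms: none
Why: Dichlorovinylation of a phenol should work because base turns trichloroethylene into dichloroacetylene and the phenoxide adds trans across this small linear electrophile, which reaches the flanked oxygen and gives the E ether.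

**Step 5**
Reactants: 6 2-[3,5-bis(benzyloxy)-4-{[(E)-1,2-dichloroethenyl]oxy}phenyl]-1,3-dioxolane
Product: 9 2-[3,5-bis(benzyloxy)-4-(ethynyloxy)phenyl]-1,3-dioxolane, via chloroalkynyl ether 7 (not isolated), via lithium aryloxyacetylide 8 (not isolated)
Conditions: n-BuLi (2.3 equiv), THF, −78 → −40 °C; then H2O–THF, −78 °C; cold work-up, used at once
Reagents that add atoms: none
Why: Dehydrochlorination to the chloroalkyne followed by lithium–chlorine exchange is the established route from 1,2-dichlorovinyl ethers to ynol ethers, and the acetal and benzyl ethers should tolerate n-BuLi at −78 °C.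

**Step 6**
Reactants: 9 2-[3,5-bis(benzyloxy)-4-(ethynyloxy)phenyl]-1,3-dioxolane; 10 methyl coumalate
Product: 12 methyl 4-[2,6-bis(benzyloxy)-4-(1,3-dioxolan-2-yl)phenoxy]benzoate, via bicyclic lactone 11 (not isolated)
Conditions: 10 (3 equiv), PhMe, 110 °C, sealed tube, BHT (cat.), slow addition of 9
Reagents that add atoms: none
Why: Proposed new method: the polarised ynol ether 9 should attack C6 of methyl coumalate (the terminus conjugated to both the lactone carbonyl and the ester) with its nucleophilic terminal carbon while the oxygen-bearing carbon bonds to C3, an asynchronous inverse-electron-demand [4+2] cycloaddition giving the 2-oxabicyclo[2.2.2]octadienone 11, which loses CO2 by cycloreversion to give the arene directly at the benzoate oxidation level. The closest known reaction type is the Diels–Alder/decarboxylation benzannulation of methyl coumalate and other 2-pyrones with ketene acetals, ynamines and alkynes, which gives para-donor-substituted benzoates; aryl ynol ethers are not documented as the 2π partner. Ring B is closed by intermolecular [4+2] cycloaddition (bonds C3'–C4' and C5'–C6') followed by retro-[4+2] extrusion of CO2. No stereocentre remains, since the two bridgehead centres of racemic 11 vanish on aromatisation. The selectivity needed is para over meta orientation of ester and aryloxy group, secured by pairing the largest HOMO coefficient (terminal alkyne carbon) with the largest LUMO coefficient (coumalate C6). The aryl ynol ether has no β-hydrogen for retro-ene decay to a ketene, both ortho positions are blocked, and no bond is formed at the crowded ether oxygen.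

**Step 7**
Reactants: 13 2,4,6-trihydroxyacetophenone
Product: 14 1-[2,4-bis(benzyloxy)-6-hydroxyphenyl]ethan-1-one
Conditions: BnBr (2.1 equiv), K2CO3, DMF, rt
Reagents that add atoms: benzyl bromide, BrCc1ccccc1
Why: Williamson benzylation with two equivalents should leave one ortho hydroxyl free, because the hydroxyl hydrogen-bonded to the acetyl carbonyl is the least nucleophilic.

**Step 8**
Reactants: 12 methyl 4-[2,6-bis(benzyloxy)-4-(1,3-dioxolan-2-yl)phenoxy]benzoate; 14 1-[2,4-bis(benzyloxy)-6-hydroxyphenyl]ethan-1-one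
Product: 15 1-[2,4-bis(benzyloxy)-6-hydroxyphenyl]-3-{4-[2,6-bis(benzyloxy)-4-(1,3-dioxolan-2-yl)phenoxy]phenyl}propane-1,3-dione
Conditions: 14 (1.3 equiv), LiN(SiMe3)2 (4 equiv), THF, −78 → 0 °C; then 12, 0 → 45 °C; AcOH quench
Reagents that add atoms: none
Why: Crossed Claisen condensation of the phenoxide–enolate of 14 with the non-enolisable benzoate (the intermolecular counterpart of the Baker–Venkataraman acyl transfer) should be driven by deprotonation of the diketone, and the acetal is stable to base.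

**Step 9**
Reactants: 15 1-[2,4-bis(benzyloxy)-6-hydroxyphenyl]-3-{4-[2,6-bis(benzyloxy)-4-(1,3-dioxolan-2-yl)phenoxy]phenyl}propane-1,3-dione
Product: 17 3,5-bis(benzyloxy)-4-{4-[5,7-bis(benzyloxy)-4-oxo-4H-chromen-2-yl]phenoxy}benzaldehyde, via flavone acetal 16 (not isolated)
Conditions: H2SO4 (cat.), AcOH, 70 °C; then H2O, 50 °C
Reagents that add atoms: water, O
Why: Acid-catalysed cyclodehydration of the o-hydroxyaryl 1,3-diketone (6-exo-trig hemiketal formation, then loss of water) is the standard flavone closure, and the added water should hydrolyse the dioxolane in the same pot.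

**Step 10**
Reactants: 17 3,5-bis(benzyloxy)-4-{4-[5,7-bis(benzyloxy)-4-oxo-4H-chromen-2-yl]phenoxy}benzaldehyde
Product: 19 5,7-bis(benzyloxy)-2-{4-[2,6-bis(benzyloxy)-4-hydroxyphenoxy]phenyl}-4H-chromen-4-one, via aryl formate 18 (not isolated)
Conditions: mCPBA, CH2Cl2, rt; aq. NaHCO3 wash; then K2CO3 (cat.), MeOH–CH2Cl2, rt
Reagents that add atoms: mCPBA, O=C(OO)c1cccc(Cl)c1
Why: Baeyer–Villiger (Dakin-type) oxidation should proceed by aryl migration assisted by the para aryloxy donor, as for alkoxy- and aryloxybenzaldehydes, and the formate is then methanolysed while the electron-poor flavone enone resists the peracid.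

**Step 11**
Reactants: 19 5,7-bis(benzyloxy)-2-{4-[2,6-bis(benzyloxy)-4-hydroxyphenoxy]phenyl}-4H-chromen-4-one
Product: 20 5,7-bis(benzyloxy)-2-{4-[2,6-bis(benzyloxy)-4-hydroxy-3-iodophenoxy]phenyl}-4H-chromen-4-one
Conditions: NIS (1.0 equiv), CH2Cl2, −20 → 0 °C, dark
Reagents that add atoms: N-iodosuccinimide, O=C1CCC(=O)N1I
Why: Electrophilic aromatic iodination should occur only on the free phenol ring, by far the most nucleophilic arene present, and its two ortho positions are equivalent, so one equivalent gives a single mono-iodide.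

**Step 12**
Reactants: 20 5,7-bis(benzyloxy)-2-{4-[2,6-bis(benzyloxy)-4-hydroxy-3-iodophenoxy]phenyl}-4H-chromen-4-one; 21 4-ethynylanisole
Product: 23 5,7-bis(benzyloxy)-6-{4-[5,7-bis(benzyloxy)-4-oxo-4H-chromen-2-yl]phenoxy}-2-(4-methoxyphenyl)-4H-chromen-4-one, via ynone 22 (not isolated)
Conditions: 21 (1.5 equiv), PdCl2(PPh3)2 (5 mol%), CO (20 bar), Et2NH–DMF, 100 °C
Reagents that add atoms: carbon monoxide, [C-]#[O+]
Why: Carbonylative Sonogashira coupling of an o-iodophenol (oxidative addition to zerovalent palladium, CO insertion, alkynyl transfer, reductive elimination) should give ynone 22, which closes 6-endo-dig by amine-promoted oxa-Michael addition, the copper-free, CO-pressurised conditions disfavouring direct alkynylation.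

**Step 13**
Reactants: 23 5,7-bis(benzyloxy)-6-{4-[5,7-bis(benzyloxy)-4-oxo-4H-chromen-2-yl]phenoxy}-2-(4-methoxyphenyl)-4H-chromen-4-one
Product: 24 cryptomerin A, 5,7-dihydroxy-6-[4-(5,7-dihydroxy-4-oxo-4H-chromen-2-yl)phenoxy]-2-(4-methoxyphenyl)-4H-chromen-4-one
Conditions: H2 (1 atm), 10% Pd/C, THF–MeOH, rt
Reagents that add atoms: none
Why: Catalytic hydrogenolysis should cleave the four aryl benzyl ethers while the aryl methyl ether, the diaryl ether and both flavone enones persist at ambient pressure and temperature.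

**Compound list**

1 | 3,4,5-trihydroxybenzaldehyde | O=Cc1cc(O)c(O)c(O)c1 | starting material
2 | 3,4,5-tris(benzyloxy)benzaldehyde | O=Cc1cc(OCc2ccccc2)c(OCc2ccccc2)c(OCc2ccccc2)c1 | intermediate
3 | 3,5-bis(benzyloxy)-4-hydroxybenzaldehyde | O=Cc1cc(OCc2ccccc2)c(O)c(OCc2ccccc2)c1 | intermediate
4 | 2-[3,5-bis(benzyloxy)-4-hydroxyphenyl]-1,3-dioxolane | Oc1c(OCc2ccccc2)cc(C2OCCO2)cc1OCc1ccccc1 | intermediate
5 | trichloroethylene | ClC=C(Cl)Cl | starting material
6 | 2-[3,5-bis(benzyloxy)-4-{[(E)-1,2-dichloroethenyl]oxy}phenyl]-1,3-dioxolane | Cl/C=C(/Cl)Oc1c(OCc2ccccc2)cc(C2OCCO2)cc1OCc1ccccc1 | intermediate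
7 | 2-[3,5-bis(benzyloxy)-4-[(chloroethynyl)oxy]phenyl]-1,3-dioxolane (not isolated) | ClC#COc1c(OCc2ccccc2)cc(C2OCCO2)cc1OCc1ccccc1 | intermediate
8 | lithium {[2,6-bis(benzyloxy)-4-(1,3-dioxolan-2-yl)phenoxy]ethynide} (not isolated) | [Li]C#COc1c(OCc2ccccc2)cc(C2OCCO2)cc1OCc1ccccc1 | intermediate
9 | 2-[3,5-bis(benzyloxy)-4-(ethynyloxy)phenyl]-1,3-dioxolane | C#COc1c(OCc2ccccc2)cc(C2OCCO2)cc1OCc1ccccc1 | intermediate
10 | methyl coumalate | COC(=O)C1=COC(=O)C=C1 | starting material
11 | methyl 8-[2,6-bis(benzyloxy)-4-(1,3-dioxolan-2-yl)phenoxy]-3-oxo-2-oxabicyclo[2.2.2]octa-5,7-diene-6-carboxylate (racemic, not isolated) | COC(=O)C1=CC2C(=O)OC1C=C2Oc1c(OCc2ccccc2)cc(C2OCCO2)cc1OCc1ccccc1 | intermediate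
12 | methyl 4-[2,6-bis(benzyloxy)-4-(1,3-dioxolan-2-yl)phenoxy]benzoate | COC(=O)c1ccc(Oc2c(OCc3ccccc3)cc(C3OCCO3)cc2OCc2ccccc2)cc1 | intermediate
13 | 2,4,6-trihydroxyacetophenone | CC(=O)c1c(O)cc(O)cc1O | starting material
14 | 1-[2,4-bis(benzyloxy)-6-hydroxyphenyl]ethan-1-one | CC(=O)c1c(O)cc(OCc2ccccc2)cc1OCc1ccccc1 | intermediate
15 | 1-[2,4-bis(benzyloxy)-6-hydroxyphenyl]-3-{4-[2,6-bis(benzyloxy)-4-(1,3-dioxolan-2-yl)phenoxy]phenyl}propane-1,3-dione | O=C(CC(=O)c1ccc(Oc2c(OCc3ccccc3)cc(C3OCCO3)cc2OCc2ccccc2)cc1)c1c(O)cc(OCc2ccccc2)cc1OCc1ccccc1 | intermediate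
16 | 5,7-bis(benzyloxy)-2-{4-[2,6-bis(benzyloxy)-4-(1,3-dioxolan-2-yl)phenoxy]phenyl}-4H-chromen-4-one (not isolated) | O=c1cc(-c2ccc(Oc3c(OCc4ccccc4)cc(C4OCCO4)cc3OCc3ccccc3)cc2)oc2cc(OCc3ccccc3)cc(OCc3ccccc3)c12 | intermediate
17 | 3,5-bis(benzyloxy)-4-{4-[5,7-bis(benzyloxy)-4-oxo-4H-chromen-2-yl]phenoxy}benzaldehyde | O=Cc1cc(OCc2ccccc2)c(Oc2ccc(-c3cc(=O)c4c(OCc5ccccc5)cc(OCc5ccccc5)cc4o3)cc2)c(OCc2ccccc2)c1 | intermediate
18 | 3,5-bis(benzyloxy)-4-{4-[5,7-bis(benzyloxy)-4-oxo-4H-chromen-2-yl]phenoxy}phenyl formate (not isolated) | O=COc1cc(OCc2ccccc2)c(Oc2ccc(-c3cc(=O)c4c(OCc5ccccc5)cc(OCc5ccccc5)cc4o3)cc2)c(OCc2ccccc2)c1 | intermediate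
19 | 5,7-bis(benzyloxy)-2-{4-[2,6-bis(benzyloxy)-4-hydroxyphenoxy]phenyl}-4H-chromen-4-one | Oc1cc(OCc2ccccc2)c(Oc2ccc(-c3cc(=O)c4c(OCc5ccccc5)cc(OCc5ccccc5)cc4o3)cc2)c(OCc2ccccc2)c1 | intermediate
20 | 5,7-bis(benzyloxy)-2-{4-[2,6-bis(benzyloxy)-4-hydroxy-3-iodophenoxy]phenyl}-4H-chromen-4-one | Oc1cc(OCc2ccccc2)c(Oc2ccc(-c3cc(=O)c4c(OCc5ccccc5)cc(OCc5ccccc5)cc4o3)cc2)c(OCc2ccccc2)c1I | intermediate
21 | 4-ethynylanisole | C#Cc1ccc(OC)cc1 | starting material
22 | 1-[2,4-bis(benzyloxy)-3-{4-[5,7-bis(benzyloxy)-4-oxo-4H-chromen-2-yl]phenoxy}-6-hydroxyphenyl]-3-(4-methoxyphenyl)prop-2-yn-1-one (not isolated) | COc1ccc(C#CC(=O)c2c(O)cc(OCc3ccccc3)c(Oc3ccc(-c4cc(=O)c5c(OCc6ccccc6)cc(OCc6ccccc6)cc5o4)cc3)c2OCc2ccccc2)cc1 | intermediate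
23 | 5,7-bis(benzyloxy)-6-{4-[5,7-bis(benzyloxy)-4-oxo-4H-chromen-2-yl]phenoxy}-2-(4-methoxyphenyl)-4H-chromen-4-one | COc1ccc(-c2cc(=O)c3c(OCc4ccccc4)c(Oc4ccc(-c5cc(=O)c6c(OCc7ccccc7)cc(OCc7ccccc7)cc6o5)cc4)c(OCc4ccccc4)cc3o2)cc1 | intermediate
24 | cryptomerin A | COc1ccc(-c2cc(=O)c3c(O)c(Oc4ccc(-c5cc(=O)c6c(O)cc(O)cc6o5)cc4)c(O)cc3o2)cc1 | target

**Step count**

Total: 13 steps. Longest linear sequence: 12 steps (steps 1–6 and 8–13); step 7 is a one-step side branch.

**Steps most likely to fail**

Step 6. Oligomerisation or hydration of the ynol ether, or thermal self-dimerisation of the coumalate, may outrun the cycloaddition, and the para orientation may erode if bond formation becomes less polarised. The fallback uses known chemistry and sets out from phenol 4: an Ullmann-type copper-catalysed O-arylation with methyl 4-iodobenzoate (CuI, picolinic acid, K3PO4, DMSO, 90 °C), conditions suited to ortho-disubstituted phenols. It comes back to the route at 12 and makes no compound outside the list (entry F0). Steps 4 and 5 are then bypassed.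

Step 5. The terminal ynol ether may be lost by hydration to the aryl acetate or by oligomerisation during work-up and concentration. The fallback sets out from 6 and replaces direct protonation by a protect-and-release sequence. The acetylide made with n-BuLi is trapped with Me3SiCl to give the isolable, storable 2-[3,5-bis(benzyloxy)-4-{[(trimethylsilyl)ethynyl]oxy}phenyl]-1,3-dioxolane F1, which is purified on base-deactivated silica. Just before the cycloaddition the silyl group is removed with K2CO3 in MeOH at 0 °C, and the solution is exchanged into toluene, which returns to the route at 9.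

Step 12. Copper-free direct alkynylation followed by 5-endo closure to a 2-arylbenzofuran, 5-exo closure of the ynone to an aurone, aminocarbonylation by diethylamine, or slow oxidative addition at the doubly ortho-flanked iodide may divert the annulation. The fallback sets out from phenol 19 and builds the ynone without palladium. Magnesium-mediated ortho-formylation (MgCl2, Et3N, paraformaldehyde, MeCN, reflux) should give 2,4-bis(benzyloxy)-3-{4-[5,7-bis(benzyloxy)-4-oxo-4H-chromen-2-yl]phenoxy}-6-hydroxybenzaldehyde F2. Addition of the lithium acetylide of 21 (2.5 equiv, THF, −78 °C, the aldehyde reacting ahead of the chromone carbonyl) should give the racemic propargylic alcohol 5,7-bis(benzyloxy)-2-[4-(2,6-bis(benzyloxy)-4-hydroxy-3-[1-hydroxy-3-(4-methoxyphenyl)prop-2-yn-1-yl]phenoxy)phenyl]-4H-chromen-4-one F3. MnO2 in CH2Cl2 oxidises F3 to ynone 22, now isolated, and Et2NH in EtOH closes it 6-endo, which returns to the route at 23.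

**Further compounds**

F0 | step 6 | none | none
F1 | step 5 | 2-[3,5-bis(benzyloxy)-4-{[(trimethylsilyl)ethynyl]oxy}phenyl]-1,3-dioxolane | C[Si](C)(C)C#COc1c(OCc2ccccc2)cc(C2OCCO2)cc1OCc1ccccc1
F2 | step 12 | 2,4-bis(benzyloxy)-3-{4-[5,7-bis(benzyloxy)-4-oxo-4H-chromen-2-yl]phenoxy}-6-hydroxybenzaldehyde | O=Cc1c(O)cc(OCc2ccccc2)c(Oc2ccc(-c3cc(=O)c4c(OCc5ccccc5)cc(OCc5ccccc5)cc4o3)cc2)c1OCc1ccccc1
F3 | step 12 | 5,7-bis(benzyloxy)-2-[4-(2,6-bis(benzyloxy)-4-hydroxy-3-[1-hydroxy-3-(4-methoxyphenyl)prop-2-yn-1-yl]phenoxy)phenyl]-4H-chromen-4-one (racemic) | COc1ccc(C#CC(O)c2c(O)cc(OCc3ccccc3)c(Oc3ccc(-c4cc(=O)c5c(OCc6ccccc6)cc(OCc6ccccc6)cc5o4)cc3)c2OCc2ccccc2)cc1
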